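## Retrosynthetic overview

1. 19 ⇐ 17 by hydrogenolysis of both O-benzyl groups; 17 ⇐ hemiketal 15 by ionic reduction (sets C2); 15 ⇐ lactone 12 + aryllithium 13 (C2–aryl bond).
2. 12 ⇐ lactone acid 7 + aryl bromide 9: C5–aryl bond by visible-light nickel/photoredox decarboxylative arylation, with C5 re-set trans to the C4 methyl (key step).
3. 7 ⇐ (S)-5-(hydroxymethyl)furan-2(5H)-one 1: one-pot anti conjugate methylation (C4) and anti enolate methylation (C3), then oxidation of CH2OH to CO2H.
4. Rings: none is built; the five-membered ring of 1 is carried through and ends as the tetrahydrofuran, and both aryl rings come from 4-bromo-2,6-dimethoxyphenol 8.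

Assumption: 1 (the cellulose-derived chiral butenolide made industrially from levoglucosenone) and 8 are bought; ring positions are numbered as in each compound's own name.

## Route

Step 1
Reactants: 1 (S)-5-(hydroxymethyl)furan-2(5H)-one
Product: 2 (S)-5-{[(tert-butyldimethylsilyl)oxy]methyl}furan-2(5H)-one
Conditions: TBSCl, imidazole, CH2Cl2, 0 °C → rt
Reagents that add atoms: tert-butyldimethylsilyl chloride, CC(C)(C)[Si](C)(C)Cl
Why: Imidazole-promoted O-silylation (silyl ether formation) removes the acidic proton before the cuprate/enolate step and adds the bulk that shields one face of the butenolide, leaving the C5 stereocentre untouched.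

Step 2
Reactants: 2 (S)-5-{[(tert-butyldimethylsilyl)oxy]methyl}furan-2(5H)-one
Product: 4 (3S,4S,5S)-5-{[(tert-butyldimethylsilyl)oxy]methyl}-3,4-dimethyldihydrofuran-2(3H)-one, via lithium enolate 3 (not isolated)
Conditions: Me2CuLi (from CuI, 2 MeLi), Et2O, −78 → −30 °C; then MeI (excess), DMPU, −30 → 0 °C
Reagents that add atoms: lithium dimethylcuprate Me2CuLi, [Li+].C[Cu-]C (made in the flask from methyllithium, [Li]C, and CuI); iodomethane, CI
Why: Tandem conjugate addition–enolate alkylation in which the Gilman reagent Me2CuLi adds 1,4 anti to the C5 CH2OTBS group, so the bought C5 centre sets C4 as S (4,5-trans), and enolate 3 is trapped in the same flask by MeI on the face anti to the new C4 methyl, giving C3 as S (3,4-trans), which is also the more stable α-epimer.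

Step 3
Reactants: 4 (3S,4S,5S)-5-{[(tert-butyldimethylsilyl)oxy]methyl}-3,4-dimethyldihydrofuran-2(3H)-one
Product: 7 (2S,3S,4S)-3,4-dimethyl-5-oxotetrahydrofuran-2-carboxylic acid, via primary alcohol 5 (not isolated), via aldehyde 6 (not isolated)
Conditions: CrO3, H2SO4, H2O, acetone, 0 °C → rt
Reagents that add atoms: water, O
Why: Jones oxidation, in which the aqueous acid cleaves the primary silyl ether and hexavalent chromium oxidises alcohol 5 through aldehyde 6 (as its hydrate) to the acid without touching C3 or C4, while the configuration at C2 does not matter because step 5 erases it.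

Step 4
Reactants: 8 4-bromo-2,6-dimethoxyphenol
Product: 9 2-(benzyloxy)-5-bromo-1,3-dimethoxybenzene
Conditions: BnBr, K2CO3, DMF, 60 °C
Reagents that add atoms: benzyl bromide, BrCc1ccccc1
Why: Williamson ether synthesis (SN2 of the phenoxide on benzyl bromide) masks the phenol, which would otherwise quench the photocatalyst in step 5 and the aryllithium in step 6.

Step 5
Reactants: 7 (2S,3S,4S)-3,4-dimethyl-5-oxotetrahydrofuran-2-carboxylic acid (1.0 equiv); 9 2-(benzyloxy)-5-bromo-1,3-dimethoxybenzene (1.5 equiv)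
Product: 12 (3S,4S,5S)-5-[4-(benzyloxy)-3,5-dimethoxyphenyl]-3,4-dimethyldihydrofuran-2(3H)-one, via cesium carboxylate 10 (not isolated), via lactonyl radical 11 (not isolated)
Conditions: Ir[dF(CF3)ppy]2(dtbbpy)PF6 (2 mol %), NiCl2·glyme (10 mol %), dtbbpy (15 mol %), Cs2CO3 (1.5 equiv), DMF, 450 nm LEDs, 25 °C
Reagents that add atoms: none
Why: Proposed new method: nickel/photoredox decarboxylative arylation applied to a γ-lactone α-acyloxy acid as a stereochemical relay, in which excited Ir[dF(CF3)ppy]2(dtbbpy)PF6 oxidises carboxylate 10, loss of CO2 gives the planar α-acyloxy radical 11 (the bought centre is erased), this radical is captured by (dtbbpy)Ni(Ar)Br formed by oxidative addition of 9 to zerovalent nickel, and reductive elimination from the resulting trivalent nickel species forms the C5–aryl bond on the face anti to the C4 methyl so that C5 is re-set as S (4,5-trans) under control of C4; the closest known reaction type is the nickel/photoredox decarboxylative cross-coupling of α-alkoxy and α-amino acids (for example tetrahydrofuran-2-carboxylic acid) with aryl halides, which to my knowledge has not been shown for lactone-borne α-acyloxy acids or used to re-set a stereocentre in this way.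

Step 6
Reactants: 12 (3S,4S,5S)-5-[4-(benzyloxy)-3,5-dimethoxyphenyl]-3,4-dimethyldihydrofuran-2(3H)-one; 9 2-(benzyloxy)-5-bromo-1,3-dimethoxybenzene
Product: 15 (3S,4S,5S)-2,5-bis[4-(benzyloxy)-3,5-dimethoxyphenyl]-3,4-dimethyltetrahydrofuran-2-ol (both C2 epimers), via aryllithium 13 (not isolated), via lithium hemiketalate 14 (not isolated)
Conditions: 9, n-BuLi, THF, −78 °C; then 12, −78 °C; then H2O
Reagents that add atoms: none
Why: Bromine–lithium exchange on 9 gives aryllithium 13, whose 1,2-addition to the lactone carbonyl stops at the tetrahedral alkoxide 14 at −78 °C, and the new C2 centre is a mixture that is planarised in step 7.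

Step 7
Reactants: 15 (3S,4S,5S)-2,5-bis[4-(benzyloxy)-3,5-dimethoxyphenyl]-3,4-dimethyltetrahydrofuran-2-ol
Product: 17 (2S,3S,4S,5S)-2,5-bis[4-(benzyloxy)-3,5-dimethoxyphenyl]-3,4-dimethyltetrahydrofuran, via oxocarbenium ion 16 (not isolated)
Conditions: Et3SiH, BF3·OEt2, CH2Cl2, −78 → −20 °C
Reagents that add atoms: none
Why: Ionic hydrogenation (Lewis acid/silane reductive deoxygenation of a hemiketal) in which BF3 ionises 15 to the 2-aryl oxocarbenium ion 16 and Et3SiH adds hydride from inside the envelope that keeps the C4 methyl pseudoequatorial, which puts the C2 aryl trans to the C3 methyl (C2 S), this all-trans isomer also being the thermodynamic one to which a cis epimer reverts through BF3-induced benzylic ionisation on warming.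

Step 8
Reactants: 17 (2S,3S,4S,5S)-2,5-bis[4-(benzyloxy)-3,5-dimethoxyphenyl]-3,4-dimethyltetrahydrofuran
Product: 19 4,4'-[(2S,3S,4S,5S)-3,4-dimethyltetrahydrofuran-2,5-diyl]bis(2,6-dimethoxyphenol), via mono-benzyl ether 18 (not isolated)
Conditions: H2 (1 atm), 10% Pd/C, EtOAc–MeOH, rt
Reagents that add atoms: none
Why: Catalytic hydrogenolysis over Pd/C removes the two O-benzyl groups one after the other (through 18) under neutral conditions that do not epimerise the four stereocentres, giving the (2S,3S,4S,5S) target.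

## Compound list

1 | (S)-5-(hydroxymethyl)furan-2(5H)-one | O=C1O[C@H](CO)C=C1 | starting material
2 | (S)-5-{[(tert-butyldimethylsilyl)oxy]methyl}furan-2(5H)-one | O=C1O[C@H](CO[Si](C)(C)C(C)(C)C)C=C1 | intermediate
3 | lithium (4S,5S)-5-{[(tert-butyldimethylsilyl)oxy]methyl}-4-methyl-4,5-dihydrofuran-2-olate | [Li]OC1=C[C@H](C)[C@@H](CO[Si](C)(C)C(C)(C)C)O1 | intermediate
4 | (3S,4S,5S)-5-{[(tert-butyldimethylsilyl)oxy]methyl}-3,4-dimethyldihydrofuran-2(3H)-one | O=C1O[C@H](CO[Si](C)(C)C(C)(C)C)[C@@H](C)[C@@H]1C | intermediate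
5 | (3S,4S,5S)-5-(hydroxymethyl)-3,4-dimethyldihydrofuran-2(3H)-one | O=C1O[C@H](CO)[C@@H](C)[C@@H]1C | intermediate
6 | (2S,3S,4S)-3,4-dimethyl-5-oxotetrahydrofuran-2-carbaldehyde | O=C1O[C@H](C=O)[C@@H](C)[C@@H]1C | intermediate
7 | (2S,3S,4S)-3,4-dimethyl-5-oxotetrahydrofuran-2-carboxylic acid | O=C1O[C@H](C(=O)O)[C@@H](C)[C@@H]1C | intermediate
8 | 4-bromo-2,6-dimethoxyphenol | COc1cc(Br)cc(OC)c1O | starting material
9 | 2-(benzyloxy)-5-bromo-1,3-dimethoxybenzene | COc1cc(Br)cc(OC)c1OCc1ccccc1 | intermediate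
10 | cesium (2S,3S,4S)-3,4-dimethyl-5-oxotetrahydrofuran-2-carboxylate | O=C1O[C@H](C([O-])=O)[C@@H](C)[C@@H]1C.[Cs+] | intermediate
11 | (3S,4S)-3,4-dimethyl-5-oxotetrahydrofuran-2-yl radical | O=C1O[CH][C@@H](C)[C@@H]1C | intermediate
12 | (3S,4S,5S)-5-[4-(benzyloxy)-3,5-dimethoxyphenyl]-3,4-dimethyldihydrofuran-2(3H)-one | O=C1O[C@H](c2cc(OC)c(OCc3ccccc3)c(OC)c2)[C@@H](C)[C@@H]1C | intermediate
13 | [4-(benzyloxy)-3,5-dimethoxyphenyl]lithium | [Li]c1cc(OC)c(OCc2ccccc2)c(OC)c1 | intermediate
14 | lithium (3S,4S,5S)-2,5-bis[4-(benzyloxy)-3,5-dimethoxyphenyl]-3,4-dimethyltetrahydrofuran-2-olate (both C2 epimers) | [Li]OC1(c2cc(OC)c(OCc3ccccc3)c(OC)c2)O[C@H](c2cc(OC)c(OCc3ccccc3)c(OC)c2)[C@@H](C)[C@@H]1C | intermediate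
15 | (3S,4S,5S)-2,5-bis[4-(benzyloxy)-3,5-dimethoxyphenyl]-3,4-dimethyltetrahydrofuran-2-ol (both C2 epimers) | OC1(c2cc(OC)c(OCc3ccccc3)c(OC)c2)O[C@H](c2cc(OC)c(OCc3ccccc3)c(OC)c2)[C@@H](C)[C@@H]1C | intermediate
16 | (3S,4S,5S)-2,5-bis[4-(benzyloxy)-3,5-dimethoxyphenyl]-3,4-dimethyl-4,5-dihydro-3H-furan-1-ium (oxocarbenium ion) | COc1cc(cc(OC)c1OCc1ccccc1)C1=[O+][C@H](c2cc(OC)c(OCc3ccccc3)c(OC)c2)[C@@H](C)[C@@H]1C | intermediate
17 | (2S,3S,4S,5S)-2,5-bis[4-(benzyloxy)-3,5-dimethoxyphenyl]-3,4-dimethyltetrahydrofuran | COc1cc(cc(OC)c1OCc1ccccc1)[C@H]1O[C@H](c2cc(OC)c(OCc3ccccc3)c(OC)c2)[C@@H](C)[C@@H]1C | intermediate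
18 | 4-[(2S,3S,4S,5S)-5-[4-(benzyloxy)-3,5-dimethoxyphenyl]-3,4-dimethyltetrahydrofuran-2-yl]-2,6-dimethoxyphenol | COc1cc(cc(OC)c1O)[C@H]1O[C@H](c2cc(OC)c(OCc3ccccc3)c(OC)c2)[C@@H](C)[C@@H]1C | intermediate
19 | 4,4'-[(2S,3S,4S,5S)-3,4-dimethyltetrahydrofuran-2,5-diyl]bis(2,6-dimethoxyphenol) (CNP0217414.3) | COc1cc([C@H]2O[C@H](c3cc(OC)c(O)c(OC)c3)[C@@H](C)[C@@H]2C)cc(OC)c1O | target

## Step count and risks

Total step count: 8 (steps 1–8, including the one-step preparation of 9).
Longest linear sequence: 7 steps (1 → 2 → 4 → 7 → 12 → 15 → 17 → 19).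

Stereochemical logic in brief: the C4 methyl centre, set in step 2 by the bought centre of 1, is never epimerisable afterwards. It controls C3 (step 2), the re-formed C5 (step 5) and, through C3, C2 (step 7), and each of these is also the thermodynamically preferred trans arrangement.

The three steps most likely to fail:

Step 5 (proposed new step). The α-acyloxy carboxylate is oxidised less readily and its radical is less nucleophilic than the usual α-alkoxy cases, and 9 is an electron-rich bromide. Protodecarboxylation, low conversion or a modest trans:cis ratio at C5 are therefore possible. The fallback uses only known chemistry; it sets out from 4 and comes back at 17. Lactone 4 is treated with aryllithium 13 (from 9 and n-BuLi, THF, −78 °C) to give the hemiketal (3S,4S,5S)-2-[4-(benzyloxy)-3,5-dimethoxyphenyl]-5-{[(tert-butyldimethylsilyl)oxy]methyl}-3,4-dimethyltetrahydrofuran-2-ol F1. Et3SiH/BF3·OEt2 (CH2Cl2, −78 °C) reduces it to the silyl ether {[(2S,3S,4S,5S)-5-[4-(benzyloxy)-3,5-dimethoxyphenyl]-3,4-dimethyltetrahydrofuran-2-yl]methoxy}(tert-butyl)dimethylsilane F2. Bu4NF (THF) frees the alcohol [(2S,3S,4S,5S)-5-[4-(benzyloxy)-3,5-dimethoxyphenyl]-3,4-dimethyltetrahydrofuran-2-yl]methanol F3, and TEMPO/PhI(OAc)2 (MeCN–H2O) oxidises it to (2S,3S,4S,5S)-5-[4-(benzyloxy)-3,5-dimethoxyphenyl]-3,4-dimethyltetrahydrofuran-2-carboxylic acid F4. This is an ordinary cyclic α-alkoxy acid, the established substrate class for the nickel/photoredox decarboxylative arylation. Coupling with 9 under the catalysts of step 5 puts the aryl group trans to the neighbouring methyl and gives 17, after which step 8 follows.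

Step 7. Hydride may be delivered to the other face of 16 (2,3-cis epimer), or the electron-rich benzylic C–O bond may be reduced further with ring opening. The fallback sets out from 15 and comes back at 17, and replaces C–H bond formation by a thermodynamically controlled C–O ring closure. LiAlH4 (THF, 0 °C) reduces 15 through its open hydroxy-ketone form to the diol (1RS,2S,3S,4S)-1,4-bis[4-(benzyloxy)-3,5-dimethoxyphenyl]-2,3-dimethylbutane-1,4-diol F5. Catalytic TsOH in CH2Cl2 (0 °C → rt) then cyclises F5 by SN1 cyclodehydration through the benzylic cation, which converges on the all-trans tetrahydrofuran 17 whatever the carbinol configurations.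

Step 2. The copper-bound enolate 3 may be methylated only sluggishly in the cuprate medium, and proton exchange between 4 and unreacted 3 may give some 3,3-dimethyl lactone. The fallback sets out from 2 and comes back at 4, and replaces the one-pot three-component coupling by two separate operations. The cuprate addition to 2 is quenched with aqueous NH4Cl to isolate (4S,5S)-5-{[(tert-butyldimethylsilyl)oxy]methyl}-4-methyldihydrofuran-2(3H)-one F6. After purification, F6 is deprotonated with LiN(SiMe3)2 (THF, −78 °C) to regenerate 3 as a copper-free lithium enolate, which MeI methylates cleanly at −78 → −40 °C anti to the C4 methyl to give 4.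

## Further compounds

F1 | step 5 | (3S,4S,5S)-2-[4-(benzyloxy)-3,5-dimethoxyphenyl]-5-{[(tert-butyldimethylsilyl)oxy]methyl}-3,4-dimethyltetrahydrofuran-2-ol | OC1(c2cc(OC)c(OCc3ccccc3)c(OC)c2)O[C@H](CO[Si](C)(C)C(C)(C)C)[C@@H](C)[C@@H]1C
F2 | step 5 | {[(2S,3S,4S,5S)-5-[4-(benzyloxy)-3,5-dimethoxyphenyl]-3,4-dimethyltetrahydrofuran-2-yl]methoxy}(tert-butyl)dimethylsilane | COc1cc(cc(OC)c1OCc1ccccc1)[C@H]1O[C@H](CO[Si](C)(C)C(C)(C)C)[C@@H](C)[C@@H]1C
F3 | step 5 | [(2S,3S,4S,5S)-5-[4-(benzyloxy)-3,5-dimethoxyphenyl]-3,4-dimethyltetrahydrofuran-2-yl]methanol | COc1cc(cc(OC)c1OCc1ccccc1)[C@H]1O[C@H](CO)[C@@H](C)[C@@H]1C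
F4 | step 5 | (2S,3S,4S,5S)-5-[4-(benzyloxy)-3,5-dimethoxyphenyl]-3,4-dimethyltetrahydrofuran-2-carboxylic acid | COc1cc(cc(OC)c1OCc1ccccc1)[C@H]1O[C@H](C(=O)O)[C@@H](C)[C@@H]1C
F5 | step 7 | (1RS,2S,3S,4S)-1,4-bis[4-(benzyloxy)-3,5-dimethoxyphenyl]-2,3-dimethylbutane-1,4-diol | O[C@H](c1cc(OC)c(OCc2ccccc2)c(OC)c1)[C@@H](C)[C@H](C)C(O)c1cc(OC)c(OCc2ccccc2)c(OC)c1
F6 | step 2 | (4S,5S)-5-{[(tert-butyldimethylsilyl)oxy]methyl}-4-methyldihydrofuran-2(3H)-one | O=C1O[C@H](CO[Si](C)(C)C(C)(C)C)[C@@H](C)C1
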